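**Retrosynthetic overview**
1. Target 21 ⇐ dienyl acetate 20 by methylene transfer to the ring C4=C5 alkene (cyclopropane last); 20 ⇐ cyclooctadienone 18 by C8 reduction and acetylation.
2. 18 (eight-membered carbocycle) ⇐ six-membered 2-methylidene-3,6-dihydro-2H-pyran 17 by a [3,3] two-atom ring expansion; 17 is made in the same flask from alkynol 16 by gold-catalysed 6-exo-dig O–C closure.
3. Enabling feature: in 17 the ring oxygen O5 lies between the exocyclic C6=CH2 and C4, and the O5–C4 bond is allylic to both the (E)-propenyl group and the butenolide C3a=C7a bond; the equatorial C7 side chain, cis to the propenyl group, holds that group axial over the methylidene carbon.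
4. 16 ⇐ tetronate triflate 14 + crotonaldehyde 15 (asymmetric Ni/Cr coupling; this carbinol centre is relayed to C6); 14 ⇐ glycolate ester 12 (Dieckmann); 12 ⇐ (R)-citronellic acid 1 (bought stereocentre; auxiliary alkylation sets C9; aldehyde-to-alkyne homologation).
5. Ring order: butenolide → dihydropyran (transient) → cyclooctadiene (ring expansion) → cyclopropane.

Key step: step 11

Remark: fused-ring locants follow cycloocta[c]furan for 18–21 (C1 lactone C=O, C3 OCH2, C3a/C9a fusion alkene, C4, C5, C6 = CH(CH3), C7, C8 = C–O, C9 = side-chain carbon) and furo[3,4-c]pyran for 17.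
Remark: (R)-citronellic acid and (R)-4-benzyloxazolidin-2-one are taken as commercial single enantiomers.

**Step 1**
Reactants: 1 (R)-citronellic acid; 2 (4R)-4-benzyl-1,3-oxazolidin-2-one
Product: 4 (4R)-4-benzyl-3-[(3R)-3,7-dimethyloct-6-enoyl]-1,3-oxazolidin-2-one, via mixed pivalic anhydride 3 (not isolated)
Conditions: PivCl, Et3N, THF, −20 °C; then 2, LiCl, −20 °C → rt
Reagents that add atoms: none
Why: N-acylation of the oxazolidinone through the mixed pivalic anhydride (LiCl/Et3N protocol) attaches the auxiliary under conditions that leave the trisubstituted alkene and the C3 stereocentre untouched.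

**Step 2**
Reactants: 4 N-acyl oxazolidinone; 5 tert-butyl bromoacetate
Product: 6 tert-butyl (3R,4R)-3-{[(4R)-4-benzyl-2-oxo-1,3-oxazolidin-3-yl]carbonyl}-4,8-dimethylnon-7-enoate
Conditions: NaHMDS, THF, −78 °C; then 5, −78 → −45 °C
Reagents that add atoms: none
Why: Evans asymmetric alkylation: the chelated Z-sodium enolate is attacked by the α-bromo ester on the face opposite the C4 benzyl group, which with the (R)-auxiliary should set C3 as R (the later C9).

**Step 3**
Reactants: 6 alkylated imide
Product: 7 tert-butyl (3R,4R)-3-(hydroxymethyl)-4,8-dimethylnon-7-enoate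
Conditions: LiBH4, THF, 0 °C
Reagents that add atoms: none
Why: Reductive removal of the auxiliary: borohydride reduces the activated exocyclic imide carbonyl far faster than the tert-butyl ester, releasing the primary alcohol and the recoverable oxazolidinone.

**Step 4**
Reactants: 7 hydroxy ester
Product: 8 tert-butyl (3R,4R)-3-formyl-4,8-dimethylnon-7-enoate
Conditions: Dess–Martin periodinane, CH2Cl2, 0 °C → rt
Reagents that add atoms: none
Why: Dess–Martin oxidation is neutral and anhydrous, so the α-branched aldehyde should form without over-oxidation, lactonisation onto the tert-butyl ester or epimerisation at C3.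

**Step 5**
Reactants: 8 aldehyde
Product: 9 tert-butyl (3R,4R)-3-ethynyl-4,8-dimethylnon-7-enoate
Conditions: Ohira–Bestmann reagent, K2CO3, MeOH, 0 °C → rt
Reagents that add atoms: dimethyl (1-diazo-2-oxopropyl)phosphonate, COP(=O)(OC)C(=[N+]=[N-])C(C)=O
Why: Seyferth–Gilbert homologation in the Ohira–Bestmann form: the diazomethylphosphonate anion made in situ olefinates the aldehyde and the alkylidene carbene rearranges to the terminal alkyne, under carbonate conditions mild enough to limit epimerisation of the α-centre.

**Step 6**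
Reactants: 9 alkynyl tert-butyl ester
Product: 10 (3R,4R)-3-ethynyl-4,8-dimethylnon-7-enoic acid
Conditions: 85% aq. H3PO4, toluene, rt
Reagents that add atoms: none
Why: Acidolysis of the tert-butyl ester by alkyl–oxygen cleavage with aqueous phosphoric acid, an acid mild enough to leave the trisubstituted alkene and the terminal alkyne unprotonated.

**Step 7**
Reactants: 10 acid; 11 methyl glycolate
Product: 12 2-methoxy-2-oxoethyl (3R,4R)-3-ethynyl-4,8-dimethylnon-7-enoate
Conditions: EDC·HCl, DMAP (cat.), CH2Cl2, 0 °C → rt
Reagents that add atoms: none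
Why: Steglich-type carbodiimide esterification with DMAP as acyl-transfer catalyst; the stereocentres are not α to the activated carbonyl and cannot epimerise.

**Step 8**
Reactants: 12 acyloxyacetate
Product: 13 3-[(3R,4R)-4,8-dimethylnon-7-en-1-yn-3-yl]-4-hydroxyfuran-2(5H)-one
Conditions: KOtBu (2.2 equiv), THF, 0 °C → rt; then 1 M HCl
Reagents that add atoms: none
Why: Dieckmann condensation: the enolate of the acyl CH2 attacks the glycolate methyl ester 5-exo-trig, and formation of the tetronate anion (a vinylogous carboxylate) drives the equilibrium to the butenolide ring.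

**Step 9**
Reactants: 13 tetronic acid
Product: 14 4-[(3R,4R)-4,8-dimethylnon-7-en-1-yn-3-yl]-5-oxo-2,5-dihydrofuran-3-yl trifluoromethanesulfonate
Conditions: Tf2O, iPr2NEt, CH2Cl2, −78 °C
Reagents that add atoms: trifluoromethanesulfonic anhydride, O=S(=O)(OS(=O)(=O)C(F)(F)F)C(F)(F)F
Why: O-sulfonylation of the vinylogous acid at O4 turns the butenolide β-carbon into a coupling site without touching a stereocentre.

**Step 10**
Reactants: 14 tetronate triflate; 15 (E)-crotonaldehyde
Product: 16 3-[(3R,4R)-4,8-dimethylnon-7-en-1-yn-3-yl]-4-[(1R,2E)-1-hydroxybut-2-en-1-yl]furan-2(5H)-one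
Conditions: CrCl2 (3 equiv), chiral oxazoline–sulfonamide ligand (antipode directing attack to the Si face of the aldehyde), proton sponge, NiCl2 (5 mol%), THF, rt
Reagents that add atoms: none
Why: Asymmetric Nozaki–Hiyama–Kishi coupling: Ni(0) inserts into the vinyl C–OTf bond, transmetalation gives a vinylchromium(III) species that adds 1,2 to the enal, and the sulfonamide ligand on chromium is expected to control the aldehyde face and give the (1R)-carbinol, with the lactone and terminal alkyne tolerated.

**Step 11**
Reactants: 16 alkynol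
Product: 18 (4Z,6R,9S)-6-methyl-9-[(2R)-6-methylhept-5-en-2-yl]-6,7-dihydrocycloocta[c]furan-1,8(3H,9H)-dione, via methylidene dihydropyran 17 (not isolated)
Conditions: Ph3PAuNTf2 (2 mol%), toluene, 23 °C; then PPh3 (6 mol%), 110–120 °C, sealed tube
Reagents that add atoms: none
Why: Cationic gold(I) π-activates the terminal alkyne, the carbinol oxygen adds anti and Markovnikov in a 6-exo-dig closure (the butenolide C=C holds the carbinol and the alkynyl-bearing carbon cis) and protodeauration gives the allyl vinyl ether 17; on heating, 17 undergoes a concerted Claisen [3,3] shift in which the exocyclic =CH2 bonds to the CH(CH3) terminus of the propenyl group while the doubly allylic O5–C4 bond breaks, so the six-membered pyran grows by two atoms into the cyclooctadienone and O5 becomes the C8 ketone oxygen. The closest known reaction types are the tandem alkynol cycloisomerisation/Claisen rearrangement and the Claisen ring expansion of 2-methylene-6-alkenyltetrahydropyrans to cyclooct-4-enones. The pyran closes in 6-exo-dig mode, whereas the eight-membered ring is not closed by cyclisation but results from ring expansion of the pyran through a bridged, bicyclo[3.3.1]-like chair transition state. C6 is set by 1,3-chirality transfer from C4 of 17: with the propenyl group axial (forced by the equatorial C7 side chain cis to it) and the methyl of the E-alkene exo in the chair, the new C–C bond forms on one face only and should give 6R, the bridged geometry makes the new C4=C5 bond Z, and C9 is carried through unchanged. The step needs O-attack at the internal alkyne carbon rather than 7-endo closure or attack by the side-chain alkene, and it needs the exocyclic enol ether to survive until it rearranges; the terminal alkyne and the pre-organised cis hydroxyl secure the first, and retiring the gold with PPh3 before heating under neutral conditions secures the second.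

**Step 12**
Reactants: 18 cyclooctadienone
Product: 19 (4Z,6R,8R,9S)-8-hydroxy-6-methyl-9-[(2R)-6-methylhept-5-en-2-yl]-6,7,8,9-tetrahydrocycloocta[c]furan-1(3H)-one
Conditions: NaBH4, CeCl3·7H2O, MeOH, −78 °C
Reagents that add atoms: none
Why: Luche reduction: the cerium-activated ketone is reduced 1,2 at low temperature without touching the dienyl lactone or enolising the acidic C9–H, and hydride is expected to arrive on the exposed peripheral face anti to the C9 side chain, giving the 8R alcohol cis to that side chain.

**Step 13**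
Reactants: 19 alcohol
Product: 20 (4Z,6R,8R,9S)-6-methyl-9-[(2R)-6-methylhept-5-en-2-yl]-1-oxo-1,3,6,7,8,9-hexahydrocycloocta[c]furan-8-yl acetate
Conditions: Ac2O, pyridine, DMAP (cat.), CH2Cl2, 0 °C → rt
Reagents that add atoms: acetic anhydride, CC(=O)OC(C)=O
Why: DMAP-catalysed acylation of the secondary alcohol installs the acetate of the target with retention at C8.

**Step 14**
Reactants: 20 dienyl acetate
Product: 21 (4S,5S,6R,8R,9S)-6-methyl-9-[(2R)-6-methylhept-5-en-2-yl]-1-oxo-4,5-methano-1,3,4,5,6,7,8,9-octahydrocycloocta[c]furan-8-yl acetate (CNP0018922.1)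
Conditions: CH2N2 (excess, Et2O), Pd(OAc)2 (5 mol%), Et2O/CH2Cl2, 0 °C
Reagents that add atoms: diazomethane, C=[N+]=[N-]
Why: Palladium-catalysed methylene transfer from diazomethane is selective for the strained cis-disubstituted ring alkene of the 1,3-diene over the tetrasubstituted butenolide alkene and the trisubstituted side-chain alkene, and the carbene should arrive on the peripheral face of C4=C5, anti to the pseudo-equatorial C6 methyl as in other 3-substituted cis-cyclooctenes, giving the cis-fused cyclopropane trans to the methyl group.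

**Compound list**
1 | (R)-citronellic acid, (3R)-3,7-dimethyloct-6-enoic acid | OC(=O)C[C@H](C)CCC=C(C)C | starting material
2 | (4R)-4-benzyl-1,3-oxazolidin-2-one | O=C1N[C@H](Cc2ccccc2)CO1 | starting material
3 | (3R)-3,7-dimethyloct-6-enoic pivalic anhydride | CC(C)(C)C(=O)OC(=O)C[C@H](C)CCC=C(C)C | intermediate
4 | (4R)-4-benzyl-3-[(3R)-3,7-dimethyloct-6-enoyl]-1,3-oxazolidin-2-one | O=C1OC[C@@H](Cc2ccccc2)N1C(=O)C[C@H](C)CCC=C(C)C | intermediate
5 | tert-butyl bromoacetate | CC(C)(C)OC(=O)CBr | starting material
6 | tert-butyl (3R,4R)-3-{[(4R)-4-benzyl-2-oxo-1,3-oxazolidin-3-yl]carbonyl}-4,8-dimethylnon-7-enoate | CC(C)(C)OC(=O)C[C@@H](C(=O)N1[C@H](Cc2ccccc2)COC1=O)[C@H](C)CCC=C(C)C | intermediate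
7 | tert-butyl (3R,4R)-3-(hydroxymethyl)-4,8-dimethylnon-7-enoate | CC(C)(C)OC(=O)C[C@@H](CO)[C@H](C)CCC=C(C)C | intermediate
8 | tert-butyl (3R,4R)-3-formyl-4,8-dimethylnon-7-enoate | CC(C)(C)OC(=O)C[C@@H](C=O)[C@H](C)CCC=C(C)C | intermediate
9 | tert-butyl (3R,4R)-3-ethynyl-4,8-dimethylnon-7-enoate | CC(C)(C)OC(=O)C[C@@H](C#C)[C@H](C)CCC=C(C)C | intermediate
10 | (3R,4R)-3-ethynyl-4,8-dimethylnon-7-enoic acid | OC(=O)C[C@@H](C#C)[C@H](C)CCC=C(C)C | intermediate
11 | methyl glycolate (methyl 2-hydroxyacetate) | COC(=O)CO | starting material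
12 | 2-methoxy-2-oxoethyl (3R,4R)-3-ethynyl-4,8-dimethylnon-7-enoate | COC(=O)COC(=O)C[C@@H](C#C)[C@H](C)CCC=C(C)C | intermediate
13 | 3-[(3R,4R)-4,8-dimethylnon-7-en-1-yn-3-yl]-4-hydroxyfuran-2(5H)-one | OC1=C(C(=O)OC1)[C@@H](C#C)[C@H](C)CCC=C(C)C | intermediate
14 | 4-[(3R,4R)-4,8-dimethylnon-7-en-1-yn-3-yl]-5-oxo-2,5-dihydrofuran-3-yl trifluoromethanesulfonate | O=S(=O)(OC1=C(C(=O)OC1)[C@@H](C#C)[C@H](C)CCC=C(C)C)C(F)(F)F | intermediate
15 | (E)-crotonaldehyde, (2E)-but-2-enal | C/C=C/C=O | starting material
16 | 3-[(3R,4R)-4,8-dimethylnon-7-en-1-yn-3-yl]-4-[(1R,2E)-1-hydroxybut-2-en-1-yl]furan-2(5H)-one | C/C=C/[C@@H](O)C1=C(C(=O)OC1)[C@@H](C#C)[C@H](C)CCC=C(C)C | intermediate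
17 | (4R,7S)-6-methylidene-7-[(2R)-6-methylhept-5-en-2-yl]-4-[(1E)-prop-1-en-1-yl]-6,7-dihydro-4H-furo[3,4-c]pyran-1(3H)-one | C=C1O[C@H](/C=C/C)C2=C(C(=O)OC2)[C@@H]1[C@H](C)CCC=C(C)C | intermediate
18 | (4Z,6R,9S)-6-methyl-9-[(2R)-6-methylhept-5-en-2-yl]-6,7-dihydrocycloocta[c]furan-1,8(3H,9H)-dione | O=C1C[C@@H](C)/C=C\C2=C(C(=O)OC2)[C@@H]1[C@H](C)CCC=C(C)C | intermediate
19 | (4Z,6R,8R,9S)-8-hydroxy-6-methyl-9-[(2R)-6-methylhept-5-en-2-yl]-6,7,8,9-tetrahydrocycloocta[c]furan-1(3H)-one | O[C@@H]1C[C@@H](C)/C=C\C2=C(C(=O)OC2)[C@@H]1[C@H](C)CCC=C(C)C | intermediate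
20 | (4Z,6R,8R,9S)-6-methyl-9-[(2R)-6-methylhept-5-en-2-yl]-1-oxo-1,3,6,7,8,9-hexahydrocycloocta[c]furan-8-yl acetate | CC(=O)O[C@@H]1C[C@@H](C)/C=C\C2=C(C(=O)OC2)[C@@H]1[C@H](C)CCC=C(C)C | intermediate
21 | (4S,5S,6R,8R,9S)-6-methyl-9-[(2R)-6-methylhept-5-en-2-yl]-1-oxo-4,5-methano-1,3,4,5,6,7,8,9-octahydrocycloocta[c]furan-8-yl acetate (CNP0018922.1) | CC(=O)O[C@@H]1C[C@@H](C)[C@@H]2C[C@@H]2C2=C(C(=O)OC2)[C@@H]1[C@H](C)CCC=C(C)C | target

**Step count and risks**
Total step count: 14. Longest linear sequence: 14 steps (1 → 21).

Most likely to fail: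

1. Step 11. The exocyclic double bond of 17 may migrate into the pyran ring, or the doubly allylic O5–C4 bond may ionise, at the temperature the thermal shift needs; the chair preference that relays C4 to C6 may also erode. Fallback: setting out from 16, the gold-catalysed cyclisation is run alone at 0 °C and the methylidene dihydropyran 17 is isolated on base-washed alumina. The rearrangement is then triggered at −78 °C in CH2Cl2 with methylaluminium bis(4-bromo-2,6-di-tert-butylphenoxide), an aluminium-promoted Claisen rearrangement of allyl vinyl ethers that avoids heating a free enol ether, and the route is rejoined at 18. This fallback makes no compound outside the list (F0).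

2. Step 10. Reagent control at the new carbinol centre may be insufficient on a small enal, and the C1′ epimer would be carried by step 11 into the C6 epimer. Fallback: setting out from 14, a carbonylative Stille coupling with (E)-tributyl(prop-1-en-1-yl)stannane (CO 1 atm, Pd(PPh3)4, LiCl, THF, 50 °C) should give the cross-conjugated dienone F1. Corey–Bakshi–Shibata reduction of F1 (the enantiomer of Me-CBS that delivers 16, catecholborane, toluene, −78 °C; the fully substituted butenolide carbon acts as the large group) should then give the (1R)-alcohol, rejoining the route at 16.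

3. Step 14. Facial discrimination in the methylene transfer may be poor, and diazomethane may add as a dipole to the electron-poor diene. Fallback: setting out from 19 (before acetylation), a hydroxyl-directed Simmons–Smith cyclopropanation is used (Et2Zn, 1 equiv, then Zn(CH2I)2·DME, 1 equiv, CH2Cl2, −20 °C). The C8 zinc alkoxide sits on the face where the methylene is needed and transannularly close to C4=C5, and limiting the carbenoid protects the side-chain alkene; this should give the cyclopropyl alcohol F2. Acetylation of F2 (Ac2O, pyridine, DMAP) rejoins the route at 21.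

**Further compounds**
F0 | step 11 | none | none
F1 | step 10 | 4-[(2E)-but-2-enoyl]-3-[(3R,4R)-4,8-dimethylnon-7-en-1-yn-3-yl]furan-2(5H)-one | C/C=C/C(=O)C1=C(C(=O)OC1)[C@@H](C#C)[C@H](C)CCC=C(C)C
F2 | step 14 | (4S,5S,6R,8R,9S)-8-hydroxy-6-methyl-9-[(2R)-6-methylhept-5-en-2-yl]-4,5-methano-4,5,6,7,8,9-hexahydrocycloocta[c]furan-1(3H)-one | O[C@@H]1C[C@@H](C)[C@@H]2C[C@@H]2C2=C(C(=O)OC2)[C@@H]1[C@H](C)CCC=C(C)C
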